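**Retrosynthetic overview**

- Locants without primes belong to the 5,7-dihydroxy half (unit 1, rings A and C); double-primed locants belong to the 7-methoxy half (unit 2, rings A'' and C''). The chain C-4–C-3–C-3''–C-4'' is a succinyl unit, so both pyranone rings are cut at C-2–C-3 / C-4–C-4a and C-2''–C-3'' / C-4''–C-4a''. This leads back to the bis(enol silane) of succinic anhydride, two symmetrical phenols and two molecules of 4-methoxybenzaldehyde.
- Enabling feature: C-2'' carries O-1'' and a 4-methoxyphenyl group, so O-1''=C-2'' can be released as an O-aryl oxocarbenium ion. Ring A'' is a phloroglucinol-type ring whose C-4a'' (ortho to O-1'' and O-5'', para to O-7'') can be acylated by C-4''. C-4a''=C-8a''–O-1''=C-2'' is thus a cationic 2-oxadiene for a formal [4+2] annulation with the C-3''=C-4'' enol silane of an anhydride.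
- Order of ring formation: C-2–C-3 by Mukaiyama addition (step 4), salt resolution, then the key step closes ring C'' (C-2''–C-3'' and C-4''–C-4a'') and, in the same flask, ring C (C-4–C-4a).
- Stereocontrol: syn additions through open transition states give both 2,3-cis relationships, the anhydride ring relays C-3 to C-3'' (trans-anhydride = 3R,3''R), and the resolution fixes the absolute configuration. One BCl3 step removes the benzyl groups and the chelated 5''-methyl group.

Key step: step 7

Remark: 2,5-bis(trimethylsilyloxy)furan is taken as a purchasable reagent.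
Remark: the route is written for the enantiomer of 1-phenylethylamine with which the less soluble salt in step 5 is that of the (2R)-acid.
Remark: racemic compounds are written in the lists as the enantiomer that is carried forward.

Step 1
Reactants: 1 4-methoxybenzaldehyde; 2 pivaloyl chloride
Product: 3 chloro(4-methoxyphenyl)methyl 2,2-dimethylpropanoate (racemic)
Conditions: ZnCl2 (2 mol%), CH2Cl2, 0 °C to rt; volatiles removed, kept as a CH2Cl2 stock solution under argon
Reagents that add atoms: none
Why: ZnCl2-catalysed addition of the acyl chloride across the aldehyde carbonyl (α-chloroalkyl ester formation) should give the chloro ester in one batch that is divided between steps 2 and 3; the chlorine-bearing carbon is racemic and is substituted in those steps.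

Step 2
Reactants: 3 chloro(4-methoxyphenyl)methyl 2,2-dimethylpropanoate; 4 3,5-bis(benzyloxy)phenol
Product: 5 [3,5-bis(benzyloxy)phenoxy](4-methoxyphenyl)methyl 2,2-dimethylpropanoate (racemic)
Conditions: 4 (1.0 equiv), 3 (1.2 equiv), Cs2CO3 (1.5 equiv), MeCN, 0 °C to rt
Reagents that add atoms: none
Why: O-Alkylation of a phenol with an α-haloalkyl ester, in which the readily ionised benzylic chloride is captured on oxygen by the caesium phenoxide and the bulky pivaloyl group suppresses acyl transfer; the acetal carbon is racemic and is planarised again in step 4.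

Step 3
Reactants: 3 chloro(4-methoxyphenyl)methyl 2,2-dimethylpropanoate; 6 3,5-dimethoxyphenol
Product: 7 (3,5-dimethoxyphenoxy)(4-methoxyphenyl)methyl 2,2-dimethylpropanoate (racemic)
Conditions: 6 (1.0 equiv), 3 (1.2 equiv), Cs2CO3 (1.5 equiv), MeCN, 0 °C to rt
Reagents that add atoms: none
Why: The same α-haloalkyl ester O-alkylation as in step 2, now with the phenol that becomes ring A'' of unit 2; the racemic acetal carbon is planarised in step 7.

Step 4
Reactants: 8 2,5-bis(trimethylsilyloxy)furan; 5 [3,5-bis(benzyloxy)phenoxy](4-methoxyphenyl)methyl 2,2-dimethylpropanoate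
Product: 11 rac-(2R)-2-{(R)-[3,5-bis(benzyloxy)phenoxy](4-methoxyphenyl)methyl}butanedioic acid, via enol silane 9 (not isolated), via rac-anhydride 10 (not isolated)
Conditions: 8 (1.3 equiv), Me3SiOTf (10 mol%), CH2Cl2, −78 °C; then H2O–THF, rt
Reagents that add atoms: water, SMILES O
Why: Mukaiyama-type addition in which Me3SiOTf removes the pivalate (a far better leaving group than the aryloxide) to give the O-aryl oxocarbenium ion, which is attacked by C-3 of the silyloxyfuran through an open antiperiplanar transition state with the anisyl group turned away from the furan ring, so that C-2 and C-3 should form syn (the erythro preference expected for cyclic enol silanes with aryl-substituted oxocarbenium ions) as a racemate, after which water cleaves enol silane 9 and opens anhydride 10.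

Step 5
Reactants: 11 rac-(2R)-2-{(R)-[3,5-bis(benzyloxy)phenoxy](4-methoxyphenyl)methyl}butanedioic acid; 12 1-phenylethylamine (the enantiomer that crystallises with the (2R)-acid)
Product: 13 bis(1-phenylethylammonium) (2R)-2-{(R)-[3,5-bis(benzyloxy)phenoxy](4-methoxyphenyl)methyl}butanedioate
Conditions: 12 (2 equiv), EtOH–EtOAc, 60 °C then 4 °C; recrystallisation to constant rotation
Reagents that add atoms: none
Why: Classical resolution by crystallisation of diastereomeric ammonium salts, which should fix the absolute configuration of the two stereocentres made in step 4 and at the same time remove any anti diastereomer.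

Step 6
Reactants: 13 bis(1-phenylethylammonium) (2R)-2-{(R)-[3,5-bis(benzyloxy)phenoxy](4-methoxyphenyl)methyl}butanedioate
Product: 15 (3R)-3-{(R)-[3,5-bis(benzyloxy)phenoxy](4-methoxyphenyl)methyl}oxolane-2,5-dione, via free diacid 14 (not isolated)
Conditions: 1 M HCl, EtOAc, 0 °C; then DCC (N,N'-dicyclohexylcarbodiimide), CH2Cl2, 0 °C to rt
Reagents that add atoms: none
Why: Acidification frees the diacid and carbodiimide-mediated cyclodehydration closes the five-membered anhydride under neutral conditions, so that the enolisable C-3 stereocentre should stay untouched.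

Step 7
Reactants: 15 (3R)-3-{(R)-[3,5-bis(benzyloxy)phenoxy](4-methoxyphenyl)methyl}oxolane-2,5-dione; 7 (3,5-dimethoxyphenoxy)(4-methoxyphenyl)methyl 2,2-dimethylpropanoate
Product: 20 (2R,2''R,3R,3''R)-5,7-bis(benzyloxy)-5'',7''-dimethoxy-2,2''-bis(4-methoxyphenyl)-2,2'',3,3''-tetrahydro-4H,4''H-[3,3''-bichromene]-4,4''-dione, via enol silane 16 (not isolated), via trans-anhydride 17 (not isolated), via keto acid 18 (not isolated), via mixed anhydride 19 (not isolated)
Conditions: tBuMe2SiOTf (1.05 equiv), Et3N (1.05 equiv), CH2Cl2, −78 to −40 °C; then 7 (1.1 equiv), tBuMe2SiOTf (20 mol%), −78 to 0 °C; then (CF3CO)2O (1.5 equiv), 0 °C to rt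
Reagents that add atoms: none
Why: Proposed new method: soft enolisation (tBuMe2SiOTf/Et3N) at the unsubstituted CH2 should give enol silane 16, the catalytic second portion of tBuMe2SiOTf ionises the pivalate of 7 to the O-aryl oxocarbenium ion, C-3'' attacks C-2'' (Mukaiyama addition) to give trans-anhydride 17, whose silyl-activated C-4'' carbonyl then acylates C-4a'' of the trioxygenated ring A'' to give 18 with return of the silyl triflate, and (CF3CO)2O activates the liberated C-4 acid as mixed anhydride 19 for the same acylation at C-4a of ring A. Taken together, the cation C-4a''=C-8a''–O-1''=C-2'' and the C-3''=C-4'' enol silane undergo a stepwise formal [4+2] annulation; the closest known reactions are the oxa-Povarov reaction of aryl oxocarbenium ions with alkenes, the one-flask enol silane formation/Mukaiyama addition to acetal-type electrophiles and the intramolecular Friedel–Crafts acylation by cyclic anhydrides, but an anhydride enol silane has not been used as the acylating 2π partner. Ring C'' and ring C each close by 6-exo-trig attack of the arene on an activated acyl carbon (electrophilic aromatic substitution with loss of a carboxylate leaving group). C-3'' is set by the resident C-3 substituent of the five-membered enol silane, the cation adding to the opposite face to give the trans-anhydride that corresponds to the 3R,3''R relationship, and C-2'' is set syn to C-3'' by the open antiperiplanar transition state described for step 4, which after ring closure is the 2'',3''-cis arrangement. The step needs enolisation at CH2 only (secured by the bulky silyl group, one equivalent of base and the hindered substituted C-3), C–C bond formation by the ketene acetal rather than by the arenes (secured by its far higher nucleophilicity) and a single acylation site per ring (the two positions ortho to the ether oxygen of each symmetrically substituted ring are equivalent, and only they reach the acyl carbon through a six-membered transition state).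

Step 8
Reactants: 20 (2R,2''R,3R,3''R)-5,7-bis(benzyloxy)-5'',7''-dimethoxy-2,2''-bis(4-methoxyphenyl)-2,2'',3,3''-tetrahydro-4H,4''H-[3,3''-bichromene]-4,4''-dione
Product: 21 (2R,2''R,3R,3''R)-5,5'',7-trihydroxy-7''-methoxy-2,2''-bis(4-methoxyphenyl)-2,2'',3,3''-tetrahydro-4H,4''H-[3,3''-bichromene]-4,4''-dione
Conditions: BCl3 (8 equiv), C6HMe5 (pentamethylbenzene, 6 equiv), CH2Cl2, −78 to 0 °C; aqueous work-up
Reagents that add atoms: none
Why: Lewis acid ether cleavage in which BCl3 should remove the two aryl benzyl ethers (benzyl cations trapped by pentamethylbenzene) and, through chelation with the C-4'' carbonyl, only the peri 5''-methyl ether, while the three non-chelated methyl ethers stay and the cold, non-basic conditions avoid enolisation at C-3 and C-3'' and retro-oxa-Michael opening at C-2 and C-2''.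

**Compound list**

1 | 4-methoxybenzaldehyde | COc1ccc(C=O)cc1 | starting material
2 | pivaloyl chloride (2,2-dimethylpropanoyl chloride) | CC(C)(C)C(Cl)=O | starting material
3 | chloro(4-methoxyphenyl)methyl 2,2-dimethylpropanoate (racemic) | COc1ccc(cc1)C(Cl)OC(=O)C(C)(C)C | intermediate
4 | 3,5-bis(benzyloxy)phenol | Oc1cc(OCc2ccccc2)cc(OCc2ccccc2)c1 | starting material
5 | [3,5-bis(benzyloxy)phenoxy](4-methoxyphenyl)methyl 2,2-dimethylpropanoate (racemic) | COc1ccc(cc1)C(OC(=O)C(C)(C)C)Oc1cc(OCc2ccccc2)cc(OCc2ccccc2)c1 | intermediate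
6 | 3,5-dimethoxyphenol | COc1cc(O)cc(OC)c1 | starting material
7 | (3,5-dimethoxyphenoxy)(4-methoxyphenyl)methyl 2,2-dimethylpropanoate (racemic) | COc1ccc(cc1)C(OC(=O)C(C)(C)C)Oc1cc(OC)cc(OC)c1 | intermediate
8 | 2,5-bis(trimethylsilyloxy)furan | C[Si](C)(C)Oc1ccc(O[Si](C)(C)C)o1 | starting material
9 | rac-(3R)-3-{(R)-[3,5-bis(benzyloxy)phenoxy](4-methoxyphenyl)methyl}-5-(trimethylsilyloxy)furan-2(3H)-one (racemate, one enantiomer drawn) | COc1ccc(cc1)[C@H](Oc1cc(OCc2ccccc2)cc(OCc2ccccc2)c1)[C@H]1C=C(O[Si](C)(C)C)OC1=O | intermediate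
10 | rac-(3R)-3-{(R)-[3,5-bis(benzyloxy)phenoxy](4-methoxyphenyl)methyl}oxolane-2,5-dione (racemate, one enantiomer drawn) | COc1ccc(cc1)[C@H](Oc1cc(OCc2ccccc2)cc(OCc2ccccc2)c1)[C@H]1CC(=O)OC1=O | intermediate
11 | rac-(2R)-2-{(R)-[3,5-bis(benzyloxy)phenoxy](4-methoxyphenyl)methyl}butanedioic acid (racemate, one enantiomer drawn) | COc1ccc(cc1)[C@H](Oc1cc(OCc2ccccc2)cc(OCc2ccccc2)c1)[C@@H](CC(O)=O)C(O)=O | intermediate
12 | 1-phenylethylamine (one enantiomer, drawn without its configuration here and in salt 13) | CC(N)c1ccccc1 | starting material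
13 | bis(1-phenylethylammonium) (2R)-2-{(R)-[3,5-bis(benzyloxy)phenoxy](4-methoxyphenyl)methyl}butanedioate | COc1ccc(cc1)[C@H](Oc1cc(OCc2ccccc2)cc(OCc2ccccc2)c1)[C@@H](CC([O-])=O)C([O-])=O.CC([NH3+])c1ccccc1.CC([NH3+])c1ccccc1 | intermediate
14 | (2R)-2-{(R)-[3,5-bis(benzyloxy)phenoxy](4-methoxyphenyl)methyl}butanedioic acid | COc1ccc(cc1)[C@H](Oc1cc(OCc2ccccc2)cc(OCc2ccccc2)c1)[C@@H](CC(O)=O)C(O)=O | intermediate
15 | (3R)-3-{(R)-[3,5-bis(benzyloxy)phenoxy](4-methoxyphenyl)methyl}oxolane-2,5-dione | COc1ccc(cc1)[C@H](Oc1cc(OCc2ccccc2)cc(OCc2ccccc2)c1)[C@H]1CC(=O)OC1=O | intermediate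
16 | (3R)-3-{(R)-[3,5-bis(benzyloxy)phenoxy](4-methoxyphenyl)methyl}-5-[tert-butyl(dimethyl)silyloxy]furan-2(3H)-one | COc1ccc(cc1)[C@H](Oc1cc(OCc2ccccc2)cc(OCc2ccccc2)c1)[C@H]1C=C(O[Si](C)(C)C(C)(C)C)OC1=O | intermediate
17 | (3R,4R)-3-{(R)-[3,5-bis(benzyloxy)phenoxy](4-methoxyphenyl)methyl}-4-[(R)-(3,5-dimethoxyphenoxy)(4-methoxyphenyl)methyl]oxolane-2,5-dione | COc1ccc(cc1)[C@H](Oc1cc(OCc2ccccc2)cc(OCc2ccccc2)c1)[C@@H]1C(=O)OC(=O)[C@H]1[C@@H](Oc1cc(OC)cc(OC)c1)c1ccc(OC)cc1 | intermediate
18 | (2R,3R)-3-[3,5-bis(benzyloxy)phenoxy]-2-[(2R,3R)-5,7-dimethoxy-2-(4-methoxyphenyl)-4-oxo-3,4-dihydro-2H-chromen-3-yl]-3-(4-methoxyphenyl)propanoic acid | COc1ccc(cc1)[C@H](Oc1cc(OCc2ccccc2)cc(OCc2ccccc2)c1)[C@H](C(O)=O)[C@H]1C(=O)c2c(OC)cc(OC)cc2O[C@H]1c1ccc(OC)cc1 | intermediate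
19 | (2R,3R)-3-[3,5-bis(benzyloxy)phenoxy]-2-[(2R,3R)-5,7-dimethoxy-2-(4-methoxyphenyl)-4-oxo-3,4-dihydro-2H-chromen-3-yl]-3-(4-methoxyphenyl)propanoic trifluoroacetic anhydride | COc1ccc(cc1)[C@H](Oc1cc(OCc2ccccc2)cc(OCc2ccccc2)c1)[C@H](C(=O)OC(=O)C(F)(F)F)[C@H]1C(=O)c2c(OC)cc(OC)cc2O[C@H]1c1ccc(OC)cc1 | intermediate
20 | (2R,2''R,3R,3''R)-5,7-bis(benzyloxy)-5'',7''-dimethoxy-2,2''-bis(4-methoxyphenyl)-2,2'',3,3''-tetrahydro-4H,4''H-[3,3''-bichromene]-4,4''-dione | COc1ccc([C@@H]2Oc3cc(OCc4ccccc4)cc(OCc4ccccc4)c3C(=O)[C@@H]2[C@H]2C(=O)c3c(OC)cc(OC)cc3O[C@H]2c2ccc(OC)cc2)cc1 | intermediate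
21 | (2R,2''R,3R,3''R)-5,5'',7-trihydroxy-7''-methoxy-2,2''-bis(4-methoxyphenyl)-2,2'',3,3''-tetrahydro-4H,4''H-[3,3''-bichromene]-4,4''-dione | COc1ccc([C@@H]2Oc3cc(O)cc(O)c3C(=O)[C@@H]2[C@H]2C(=O)c3c(O)cc(OC)cc3O[C@H]2c2ccc(OC)cc2)cc1 | target

Total step count: 8. Longest linear sequence: 7 steps (steps 1, 2, 4, 5, 6, 7, 8); step 3 is a one-step branch from compound 3.

**Steps most likely to fail**

Step 7 (key step). What may go wrong:
- silylation at the substituted α-carbon, or double silylation towards an aromatic bis(silyloxy)furan, with loss of the C-3 configuration and β-elimination of the aryloxide;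
- insufficient facial or simple diastereoselection in the C-2''–C-3'' bond formation;
- competing trifluoroacetylation of the still open electron-rich ring;
- acid-induced ionisation of the anisyl-substituted benzylic C–O bonds.

Fallback (known chemistry only): the single-flask annulation is dissected into separately run, individually precedented reactions with a different acylating species. It sets out from 15. Compounds 15 and 7 are combined under the enol silane formation/Mukaiyama addition conditions at −78 °C and quenched cold, so that trans-anhydride 17 is isolated and freed from diastereomers. Hydrolysis (H2O–THF) gives (2R,3R)-2-{(R)-[3,5-bis(benzyloxy)phenoxy](4-methoxyphenyl)methyl}-3-[(R)-(3,5-dimethoxyphenoxy)(4-methoxyphenyl)methyl]butanedioic acid F1. Oxalyl chloride with catalytic DMF converts it into the corresponding butanedioyl dichloride F2. A classical double intramolecular Friedel–Crafts acylation with SnCl4 in CH2Cl2 at −40 °C then closes both pyranone rings and comes back to the route at 20.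

Step 4. What may go wrong:
- premature ionisation and hydrolysis of the acid-labile acylal 5 back to aldehyde and phenol;
- Friedel–Crafts self-alkylation of its electron-rich ring by the cation;
- erosion of the syn selectivity through reversible ionisation.

Fallback: the cation is made on demand from a robust monothioacetal by a thiophile instead of from an acylal by a silyl triflate. It sets out from 4. 4-Methoxybenzyl phenyl sulfide F3 (from thiophenol, 4-methoxybenzyl chloride and K2CO3) is chlorinated with N-chlorosuccinimide to 1-[chloro(phenylsulfanyl)methyl]-4-methoxybenzene F4. F4 is trapped with 4 and Cs2CO3 to give 1,3-bis(benzyloxy)-5-[(4-methoxyphenyl)(phenylsulfanyl)methoxy]benzene F5, which is stable to chromatography. Methyl triflate (CH2Cl2, −78 °C) in the presence of 8 then releases the same oxocarbenium ion and should give 9, and the same hydrolysis comes back to the route at 11.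

Step 8. What may go wrong:
- epimerisation at C-3 and C-3'' through boron enolates of the chelated ketones;
- ring opening towards chalcones;
- C-benzylation of the phloroglucinol ring by untrapped benzyl cations;
- over- or under-demethylation.

Fallback: the two cleavages are separated and the benzyl groups are removed without any Lewis acid. It sets out from 20. Hydrogenolysis (H2, Pd/C, EtOAc–THF, rt) should give (2R,2''R,3R,3''R)-5,7-dihydroxy-5'',7''-dimethoxy-2,2''-bis(4-methoxyphenyl)-2,2'',3,3''-tetrahydro-4H,4''H-[3,3''-bichromene]-4,4''-dione F6. Chelation-controlled demethylation of the peri 5''-methyl ether with AlCl3 in MeCN at rt then comes back to the route at 21.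

**Further compounds**

F1 | step 7 | (2R,3R)-2-{(R)-[3,5-bis(benzyloxy)phenoxy](4-methoxyphenyl)methyl}-3-[(R)-(3,5-dimethoxyphenoxy)(4-methoxyphenyl)methyl]butanedioic acid | COc1ccc(cc1)[C@H](Oc1cc(OCc2ccccc2)cc(OCc2ccccc2)c1)[C@H](C(O)=O)[C@@H](C(O)=O)[C@@H](Oc1cc(OC)cc(OC)c1)c1ccc(OC)cc1
F2 | step 7 | (2R,3R)-2-{(R)-[3,5-bis(benzyloxy)phenoxy](4-methoxyphenyl)methyl}-3-[(R)-(3,5-dimethoxyphenoxy)(4-methoxyphenyl)methyl]butanedioyl dichloride | COc1ccc(cc1)[C@H](Oc1cc(OCc2ccccc2)cc(OCc2ccccc2)c1)[C@H](C(Cl)=O)[C@@H](C(Cl)=O)[C@@H](Oc1cc(OC)cc(OC)c1)c1ccc(OC)cc1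
F3 | step 4 | 4-methoxybenzyl phenyl sulfide | COc1ccc(CSc2ccccc2)cc1
F4 | step 4 | 1-[chloro(phenylsulfanyl)methyl]-4-methoxybenzene (racemic) | COc1ccc(cc1)C(Cl)Sc1ccccc1
F5 | step 4 | 1,3-bis(benzyloxy)-5-[(4-methoxyphenyl)(phenylsulfanyl)methoxy]benzene (racemic) | COc1ccc(cc1)C(Sc1ccccc1)Oc1cc(OCc2ccccc2)cc(OCc2ccccc2)c1
F6 | step 8 | (2R,2''R,3R,3''R)-5,7-dihydroxy-5'',7''-dimethoxy-2,2''-bis(4-methoxyphenyl)-2,2'',3,3''-tetrahydro-4H,4''H-[3,3''-bichromene]-4,4''-dione | COc1ccc([C@@H]2Oc3cc(O)cc(O)c3C(=O)[C@@H]2[C@H]2C(=O)c3c(OC)cc(OC)cc3O[C@H]2c2ccc(OC)cc2)cc1
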